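In a one-step world with a single time constant, each first end group that reacted would have become a link, so links and free first ends would add up to the charge; the epsilon run does not behave so. We want the chain length and the reacted part for the flask followed so far as the theta run.

in all of them: first end groups 0.053 M
- theta: second end groups 0.98 equiv; protic impurity 0.0106 M; the very flask that is asked about, followed so far
- epsilon: second end groups 0.98 equiv; protic impurity 0.0053 M; run made earlier
- flask: second end groups 0.980 equiv; protic impurity 0.0106 M; time 12 min

theta run (percent of the first end groups charged)

| time / s | links / % | first end groups / % |
|---|---|---|
| 10.0 | 45 | 48 |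
| 20.0 | 54 | 37 |
| 40.0 | 63 | 25 |
| 60.0 | 64 | 21 |
| 80.0 | 65 | 20 |
| 90.0 | 66 | 19 |
| 120 | 61 | 16 |

epsilon run (percent of the first end groups charged)

| time / min | links / % | first end groups / % |
|---|---|---|
| 1.33 | 66 | 24 |
| 2.50 | 66 | 22 |
| 4.00 | 68 | 23 |
| 5.00 | 64 | 23 |
| 6.00 | 66 | 23 |
| 8.00 | 68 | 23 |

(readings scatter by 1.5 percentage points)

- each molecule carries two end groups: a chain counts once for every two ends that are left, dead ends included; the units are half of the end groups of the two monomers charged
- what was read earlier has a scatter of 1.5 percentage points, one standard deviation

1. average number of monomer units in a chain (unreacted monomers counted as chains of one) at 12 min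
2. part of the first end groups that has reacted at 12 min

In the epsilon run, links and first end groups leave a mean gap of 10.7%, close to the 10.0% of protic impurity charged, so we read the gap as capped first ends. The ten plateau readings of links, epsilon's and theta's from 60.0 s on, average 65.4%, and the asked flask carries 20.0% of impurity per first end, so we reckon its reacted part at 85.4%. This sum of link plateau and impurity per first end is our bench rule, the end-group ledger. Units are 99.0% of the first ends charged and each link removes one chain, so we reckon a chain length of 2.95.

The ledger counts the impurity as fully capped by the asked time, so the border we test is a ratio of times. In theta the impurity left, read from the gap, falls from 11.0% to 5.00% between 20.0 s and 60.0 s, a rough time constant of 50.7 s at 27.7% free first ends. We take capping as pseudo-first-order in impurity, its clock scaling inversely with free first ends. Putting our first answer back in, 14.6% free, gives 96.1 s. The asked time is 7.49 such constants, and by this estimate 0.0559% of the impurity remains, so we keep the ledger for the asked flask.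

The forecast, reasoning “the reaction has stopped, so this is equilibrium”, gives a chain length of 2.65 and a reacted part of 81.6%.

At 12 min the asked flask gives a chain length of 2.88 and a reacted part of 85.2%, with links at 64.6%, quenched substrate at 20.0% and 0.037% of the impurity left.

    first end groups → decomposition product (k = 4.96 × 10⁻⁵ s⁻¹)
    first end groups + protic impurity → quenched substrate (k = 1.19 M⁻¹ s⁻¹)
    second end groups → decomposed reagent (k = 0.0278 s⁻¹)
    first end groups + second end groups → links + by-product (k = 1.93 M⁻¹ s⁻¹)

A neighbour flask with 0.0042 M of protic impurity has 7.92% per first end, so the ledger gives 73.3% reacted and again a chain length of 2.95, with a clock of 52.6 s. That neighbour flask holds 0% of its impurity at the end, its links stand at 66.4%, its chain length is 3.04, and its reacted part is 75.3%.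

The readings are calculated for an exercise.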